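**Retrosynthetic overview**
- The target is a 2-methyl-3-alkyl-1,4-naphthoquinone. The last operations are oxidative demethylation of a 4-methoxy-1-naphthol and removal of a silyl ether from the C5′ hydroxyl.
- Key disconnection: ring B (the quinone ring C1–C2–C3–C4–C4a–C8a) is cut into three pieces. These are a methoxy(phenyl)carbene chromium complex (C1 plus ring A with C8a and C4a), an internal alkyne (C2 with its methyl, C3 with the side-chain CH2) and one CO ligand (C4). C1 and C4 both end as C=O, so either orientation of the alkyne gives the same quinone.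
- The alkyne is a skipped enyne, made from a propynyl Grignard reagent and the E-allylic bromide that carries C1′.
- The C20 chain comes from a vinylogous Mukaiyama aldol of (3R,7R)-3,7,11-trimethyldodecanal with the silyl dienolate of methyl 3-methylbut-2-enoate, which sets C5′ (S) and the 2′E alkene. C7′ and C11′ come from asymmetric hydrogenation of (2E,6E)-farnesol.
- Ring order: ring A is bought as the phenyl group; ring B is the only ring formed, in the benzannulation.

Key step: step 10

Assumption: the L-tryptophan promoter of step 4 is taken to leave the Re face of the aldehyde open (accepted model: aldehyde bound to boron cis to the indolylmethyl arm), to be confirmed by Mosher ester analysis with the D-reagent used otherwise; in step 1 the ligand enantiomer is the one that gives the 3R,7R alcohol.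

**Route**

Step 1
Reactants: 1 (2E,6E)-farnesol
Product: 2 (3R,7R)-3,7,11-trimethyldodecan-1-ol
Conditions: H2 (50 bar), [Ir(cod)(L)][B(C6H3-3,5-(CF3)2)4] (1 mol%, L = enantiopure 8-(di-tert-butylphosphinooxy)-2-phenyl-5,6,7,8-tetrahydroquinoline), CH2Cl2, rt
Reagents that add atoms: none
Why: Iridium P,N-ligand catalysed asymmetric hydrogenation of trisubstituted alkenes should saturate all three double bonds, the catalyst setting C3 and C7 as R,R by enantioface control on the two E-alkenes while the terminal alkene gives no stereocentre.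

Step 2
Reactants: 2 (3R,7R)-3,7,11-trimethyldodecan-1-ol
Product: 3 (3R,7R)-3,7,11-trimethyldodecanal
Conditions: TEMPO (10 mol%), PhI(OAc)2 (1.1 equiv), CH2Cl2, rt
Reagents that add atoms: none
Why: The oxoammonium-mediated (TEMPO) oxidation should stop at the aldehyde, and the β-stereocentre cannot epimerise.

Step 3
Reactants: 4 methyl 3-methylbut-2-enoate
Product: 6 (1Z)-1-methoxy-3-methyl-1-[(tert-butyldimethylsilyl)oxy]buta-1,3-diene, via lithium dienolate 5 (not isolated)
Conditions: LiN(iPr)2, THF, −78 °C; TBSCl, DMPU, −78 °C → rt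
Reagents that add atoms: tert-butyldimethylsilyl chloride, CC(C)(C)[Si](C)(C)Cl
Why: γ-Deprotonation of the enoate by the amide base followed by O-silylation of the extended enolate (silyl ketene acetal formation) should give the silyl dienolate, expected mainly as the 1Z isomer, whose geometry is lost in the next step.

Step 4
Reactants: 3 (3R,7R)-3,7,11-trimethyldodecanal; 6 (1Z)-1-methoxy-3-methyl-1-[(tert-butyldimethylsilyl)oxy]buta-1,3-diene
Product: 7 methyl (2E,5S,7R,11R)-5-hydroxy-3,7,11,15-tetramethylhexadec-2-enoate
Conditions: N-tosyl-L-tryptophan, PhBCl2, CH2Cl2, rt, evaporate (B-phenyl oxazaborolidinone, 1.0 equiv); 6 (1.5 equiv), iPrOH (1.2 equiv), EtCN, −78 °C; aq NaHCO3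
Reagents that add atoms: none
Why: In this vinylogous Mukaiyama aldol reaction the boron-bound aldehyde is attacked by the γ-carbon of the dienolate in an open transition state, the s-trans diene giving the 2E-enoate, and the tryptophan-derived oxazaborolidinone should shield the Si face so that Re-face attack sets C5 as S under reagent control, the remote C7 methyl exerting little bias.

Step 5
Reactants: 7 methyl (2E,5S,7R,11R)-5-hydroxy-3,7,11,15-tetramethylhexadec-2-enoate
Product: 8 methyl (2E,5S,7R,11R)-5-[(tert-butyldimethylsilyl)oxy]-3,7,11,15-tetramethylhexadec-2-enoate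
Conditions: TBSOTf (1.3 equiv), 2,6-lutidine, CH2Cl2, −78 → 0 °C
Reagents that add atoms: tert-butyldimethylsilyl trifluoromethanesulfonate, CC(C)(C)[Si](C)(C)OS(=O)(=O)C(F)(F)F
Why: Silylation of the secondary alcohol with a silyl triflate and a hindered base is a standard protection that masks the hydroxyl against the later bromination, Grignard and ketene-forming steps.

Step 6
Reactants: 8 methyl (2E,5S,7R,11R)-5-[(tert-butyldimethylsilyl)oxy]-3,7,11,15-tetramethylhexadec-2-enoate
Product: 9 (2E,5S,7R,11R)-5-[(tert-butyldimethylsilyl)oxy]-3,7,11,15-tetramethylhexadec-2-en-1-ol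
Conditions: iBu2AlH (2.5 equiv), CH2Cl2, −78 °C; aq potassium sodium tartrate
Reagents that add atoms: none
Why: 1,2-Reduction of the conjugated ester by the aluminium hydride at low temperature should give the E-allylic alcohol without touching the silyl ether or the alkene geometry.

Step 7
Reactants: 9 (2E,5S,7R,11R)-5-[(tert-butyldimethylsilyl)oxy]-3,7,11,15-tetramethylhexadec-2-en-1-ol
Product: 10 (2E,5S,7R,11R)-1-bromo-5-[(tert-butyldimethylsilyl)oxy]-3,7,11,15-tetramethylhexadec-2-ene
Conditions: CBr4, PPh3, CH2Cl2, 0 °C; used crude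
Reagents that add atoms: carbon tetrabromide, BrC(Br)(Br)Br
Why: The Appel bromination displaces the oxyphosphonium ion of the primary allylic alcohol by SN2 under neutral conditions, which should preserve the E geometry and the silyl ether.

Step 8
Reactants: 10 (2E,5S,7R,11R)-1-bromo-5-[(tert-butyldimethylsilyl)oxy]-3,7,11,15-tetramethylhexadec-2-ene; 11 prop-1-yn-1-ylmagnesium bromide
Product: 12 tert-butyldimethyl{[(5E,8S,10R,14R)-6,10,14,18-tetramethylnonadec-5-en-2-yn-8-yl]oxy}silane
Conditions: 11 (2 equiv), CuI (10 mol%), THF, 0 → 50 °C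
Reagents that add atoms: none
Why: Copper-catalysed coupling of an alkynyl Grignard reagent with a primary allylic bromide (alkynylcopper SN2 substitution) should join at the unhindered CH2 terminus with retention of the E-alkene to give the skipped enyne.

Step 9
Reactants: 13 chromium hexacarbonyl; 14 phenyllithium
Product: 16 pentacarbonyl[methoxy(phenyl)methylidene]chromium, via lithium acylchromate 15 (not isolated)
Conditions: Et2O, 0 °C → rt; Me3OBF4, CH2Cl2, 0 °C
Reagents that add atoms: trimethyloxonium tetrafluoroborate, C[O+](C)C.F[B-](F)(F)F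
Why: In this Fischer carbene synthesis phenyllithium adds to a CO ligand to give the acylmetalate, whose oxygen is then methylated by the oxonium salt.

Step 10
Reactants: 12 tert-butyldimethyl{[(5E,8S,10R,14R)-6,10,14,18-tetramethylnonadec-5-en-2-yn-8-yl]oxy}silane; 16 pentacarbonyl[methoxy(phenyl)methylidene]chromium
Product: 18 2-{(2E,5S,7R,11R)-5-[(tert-butyldimethylsilyl)oxy]-3,7,11,15-tetramethylhexadec-2-en-1-yl}-4-methoxy-3-methylnaphthalen-1-ol, via tricarbonylchromium naphthol complex 17 (not isolated)
Conditions: 16 (1.5 equiv), THF (degassed), 55 °C, Ar; then air, Et2O, rt; crude 18 taken on at once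
Reagents that add atoms: none
Why: On warming, 16 loses one CO, the alkyne of 12 coordinates and inserts into the Cr=C bond to give an η3-vinylcarbene, a CO ligand inserts to give an η4-vinylketene, and this closes onto the phenyl ortho carbon and tautomerises to the Cr(CO)3-bound naphthol 17, which air demetalates to 18. The closest known reaction type is the Dötz benzannulation of aryl(alkoxy)carbene chromium complexes with internal dialkylalkynes, a well-established entry to precursors of 2,3-dialkyl-1,4-naphthoquinones. Ring B is closed by 6π-electrocyclisation of the dienylketene (a formal [3+2+1] assembly), forming C1–C2, C3–C4 and C4–C4a of the future quinone. No stereocentre is created, and the three existing ones and the E-alkene are remote from the metal and should be untouched under neutral conditions at 55 °C. The step needs only chemoselectivity: the alkyne must insert in preference to the trisubstituted alkene, which the far higher affinity of the unsaturated chromium for alkynes and the one-carbon tether (too short for intramolecular cyclopropanation or ketene [2+2] capture) secure, and phenol formation must win over indene or cyclobutenone formation, which the methoxy(aryl)carbene and the donor solvent favour. Regiochemistry (larger substituent expected next to OH) is of no consequence, because the regioisomer with methyl and side chain exchanged gives the same quinone once C1 and C4 are both carbonyls.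

Step 11
Reactants: 18 2-{(2E,5S,7R,11R)-5-[(tert-butyldimethylsilyl)oxy]-3,7,11,15-tetramethylhexadec-2-en-1-yl}-4-methoxy-3-methylnaphthalen-1-ol
Product: 19 2-{(2E,5S,7R,11R)-5-[(tert-butyldimethylsilyl)oxy]-3,7,11,15-tetramethylhexadec-2-en-1-yl}-3-methylnaphthalene-1,4-dione
Conditions: (NH4)2Ce(NO3)6 (2.5 equiv), MeCN/H2O 4:1, 0 °C, short reaction time
Reagents that add atoms: water, O
Why: Oxidative demethylation of the 4-methoxy-1-naphthol by the cerium oxidant (two one-electron oxidations, water addition at C4 and loss of methanol) should be fast enough at 0 °C to spare the trisubstituted alkene and the silyl ether, and both alkyne orientations from step 10 converge here.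

Step 12
Reactants: 19 2-{(2E,5S,7R,11R)-5-[(tert-butyldimethylsilyl)oxy]-3,7,11,15-tetramethylhexadec-2-en-1-yl}-3-methylnaphthalene-1,4-dione
Product: 20 2-[(2E,5S,7R,11R)-5-hydroxy-3,7,11,15-tetramethylhexadec-2-en-1-yl]-3-methylnaphthalene-1,4-dione
Conditions: HF·pyridine, pyridine, THF, 0 °C → rt, dark
Reagents that add atoms: none
Why: Fluoride cleavage of the secondary silyl ether with buffered HF·pyridine avoids the basic conditions that degrade 3-allyl-2-methylnaphthoquinones and leaves the three stereocentres and the E-alkene untouched.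

**Compound list**
1 | (2E,6E)-farnesol | OC/C=C(\C)CC/C=C(\C)CCC=C(C)C | starting material
2 | (3R,7R)-3,7,11-trimethyldodecan-1-ol | OCC[C@H](C)CCC[C@H](C)CCCC(C)C | intermediate
3 | (3R,7R)-3,7,11-trimethyldodecanal | O=CC[C@H](C)CCC[C@H](C)CCCC(C)C | intermediate
4 | methyl 3-methylbut-2-enoate | COC(=O)C=C(C)C | starting material
5 | lithium (1E)-1-methoxy-3-methylbuta-1,3-dien-1-olate (O–Li cis to C3) | C=C(C)/C=C(/OC)[O-].[Li+] | intermediate
6 | (1Z)-1-methoxy-3-methyl-1-[(tert-butyldimethylsilyl)oxy]buta-1,3-diene | C=C(C)/C=C(/OC)O[Si](C)(C)C(C)(C)C | intermediate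
7 | methyl (2E,5S,7R,11R)-5-hydroxy-3,7,11,15-tetramethylhexadec-2-enoate | COC(=O)/C=C(\C)C[C@@H](O)C[C@H](C)CCC[C@H](C)CCCC(C)C | intermediate
8 | methyl (2E,5S,7R,11R)-5-[(tert-butyldimethylsilyl)oxy]-3,7,11,15-tetramethylhexadec-2-enoate | COC(=O)/C=C(\C)C[C@@H](O[Si](C)(C)C(C)(C)C)C[C@H](C)CCC[C@H](C)CCCC(C)C | intermediate
9 | (2E,5S,7R,11R)-5-[(tert-butyldimethylsilyl)oxy]-3,7,11,15-tetramethylhexadec-2-en-1-ol | OC/C=C(\C)C[C@@H](O[Si](C)(C)C(C)(C)C)C[C@H](C)CCC[C@H](C)CCCC(C)C | intermediate
10 | (2E,5S,7R,11R)-1-bromo-5-[(tert-butyldimethylsilyl)oxy]-3,7,11,15-tetramethylhexadec-2-ene | BrC/C=C(\C)C[C@@H](O[Si](C)(C)C(C)(C)C)C[C@H](C)CCC[C@H](C)CCCC(C)C | intermediate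
11 | prop-1-yn-1-ylmagnesium bromide | CC#C[Mg]Br | starting material
12 | tert-butyldimethyl{[(5E,8S,10R,14R)-6,10,14,18-tetramethylnonadec-5-en-2-yn-8-yl]oxy}silane | CC#CC/C=C(\C)C[C@@H](O[Si](C)(C)C(C)(C)C)C[C@H](C)CCC[C@H](C)CCCC(C)C | intermediate
13 | chromium hexacarbonyl | O=C=[Cr](=C=O)(=C=O)(=C=O)(=C=O)=C=O | starting material
14 | phenyllithium | [Li]c1ccccc1 | starting material
15 | lithium pentacarbonyl[oxido(phenyl)methylidene]chromate | [Li+].[O-]C(c1ccccc1)=[Cr](=C=O)(=C=O)(=C=O)(=C=O)=C=O | intermediate
16 | pentacarbonyl[methoxy(phenyl)methylidene]chromium | COC(c1ccccc1)=[Cr](=C=O)(=C=O)(=C=O)(=C=O)=C=O | intermediate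
17 | tricarbonylchromium complex of 18, chromium η6-bound to the new oxygenated ring (mixture of planar diastereomers; η6 bonding written as a dot-separated pair) | COc1c(C)c(C/C=C(\C)C[C@@H](O[Si](C)(C)C(C)(C)C)C[C@H](C)CCC[C@H](C)CCCC(C)C)c(O)c2ccccc12.O=C=[Cr](=C=O)=C=O | intermediate
18 | 2-{(2E,5S,7R,11R)-5-[(tert-butyldimethylsilyl)oxy]-3,7,11,15-tetramethylhexadec-2-en-1-yl}-4-methoxy-3-methylnaphthalen-1-ol | COc1c(C)c(C/C=C(\C)C[C@@H](O[Si](C)(C)C(C)(C)C)C[C@H](C)CCC[C@H](C)CCCC(C)C)c(O)c2ccccc12 | intermediate
19 | 2-{(2E,5S,7R,11R)-5-[(tert-butyldimethylsilyl)oxy]-3,7,11,15-tetramethylhexadec-2-en-1-yl}-3-methylnaphthalene-1,4-dione | CC1=C(C/C=C(\C)C[C@@H](O[Si](C)(C)C(C)(C)C)C[C@H](C)CCC[C@H](C)CCCC(C)C)C(=O)c2ccccc2C1=O | intermediate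
20 | 2-[(2E,5S,7R,11R)-5-hydroxy-3,7,11,15-tetramethylhexadec-2-en-1-yl]-3-methylnaphthalene-1,4-dione | CC1=C(C/C=C(\C)C[C@@H](O)C[C@H](C)CCC[C@H](C)CCCC(C)C)C(=O)c2ccccc2C1=O | target

**Step count**
Total: 12 steps. Longest linear sequence: 10 steps (steps 1, 2, 4, 5, 6, 7, 8, 10, 11, 12, from farnesol).

**Steps most likely to fail, with fallbacks**

Step 10. The vinylketene intermediate may divert to cyclobutenone, indene or furan products, or the carbene complex may decompose before it takes up the hindered alkyne, so that little naphthol forms. The fallback attaches the chain to a preformed naphthalene; it sets out from bromide 10 and comes back to the route at quinone 19. Purchased 1,4-dimethoxy-2-methylnaphthalene is brominated (Br2, CH2Cl2, 0 °C) to 2-bromo-1,4-dimethoxy-3-methylnaphthalene F1. With Mg in THF this gives (1,4-dimethoxy-3-methylnaphthalen-2-yl)magnesium bromide F2. Copper-catalysed (CuBr·SMe2) SN2 coupling of F2 with 10 should give tert-butyl{[(2E,5S,7R,11R)-1-(1,4-dimethoxy-3-methylnaphthalen-2-yl)-3,7,11,15-tetramethylhexadec-2-en-5-yl]oxy}dimethylsilane F3 with the E-alkene retained. Oxidation of F3 with (NH4)2Ce(NO3)6 in MeCN/H2O then gives 19.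

Step 4. Facial selectivity may be poor, because the promoter must override a remote β-methyl stereocentre and its sense rests on a model; α-attack of the dienolate may also compete. The fallback sets the carbinol by allylboration; it sets out from aldehyde 3 and comes back at silyl ether 8. Brown allylation of 3 with purchased B-allyldiisopinocampheylborane derived from (−)-α-pinene (Et2O, −78 °C, then NaOH/H2O2), which should add to the Re face of unhindered aldehydes, should give (4R,6R,10R)-6,10,14-trimethylpentadec-1-en-4-ol F4. F4 has the same spatial arrangement as C5 of 7; the descriptor differs only through the priority rules. Silylation (TBSOTf, 2,6-lutidine) gives tert-butyldimethyl{[(4R,6R,10R)-6,10,14-trimethylpentadec-1-en-4-yl]oxy}silane F5. Wacker oxidation (PdCl2, CuCl, O2, DMF/H2O) gives (4S,6R,10R)-4-[(tert-butyldimethylsilyl)oxy]-6,10,14-trimethylpentadecan-2-one F6. Horner–Wadsworth–Emmons olefination of F6 with trimethyl phosphonoacetate and NaH in THF gives 8 after chromatographic removal of the 2Z isomer.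

Step 8. The alkynylcopper may attack the tertiary terminus (SN2′), or the labile allylic bromide may equilibrate and scramble the E geometry before coupling. The fallback sets out from bromide 10 and comes back at enyne 12. Stille coupling of 10 with purchased tributyl(prop-1-yn-1-yl)stannane [Pd(PPh3)4, THF, 50 °C] goes through a π-allylpalladium intermediate that is attacked at its unsubstituted terminus and should give 12 directly; no new intermediate is made.

**Further compounds**
F1 | step 10 | 2-bromo-1,4-dimethoxy-3-methylnaphthalene | COc1c(C)c(Br)c(OC)c2ccccc12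
F2 | step 10 | (1,4-dimethoxy-3-methylnaphthalen-2-yl)magnesium bromide | COc1c(C)c([Mg]Br)c(OC)c2ccccc12
F3 | step 10 | tert-butyl{[(2E,5S,7R,11R)-1-(1,4-dimethoxy-3-methylnaphthalen-2-yl)-3,7,11,15-tetramethylhexadec-2-en-5-yl]oxy}dimethylsilane | COc1c(C)c(C/C=C(\C)C[C@@H](O[Si](C)(C)C(C)(C)C)C[C@H](C)CCC[C@H](C)CCCC(C)C)c(OC)c2ccccc12
F4 | step 4 | (4R,6R,10R)-6,10,14-trimethylpentadec-1-en-4-ol | C=CC[C@@H](O)C[C@H](C)CCC[C@H](C)CCCC(C)C
F5 | step 4 | tert-butyldimethyl{[(4R,6R,10R)-6,10,14-trimethylpentadec-1-en-4-yl]oxy}silane | C=CC[C@@H](O[Si](C)(C)C(C)(C)C)C[C@H](C)CCC[C@H](C)CCCC(C)C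
F6 | step 4 | (4S,6R,10R)-4-[(tert-butyldimethylsilyl)oxy]-6,10,14-trimethylpentadecan-2-one | CC(=O)C[C@@H](O[Si](C)(C)C(C)(C)C)C[C@H](C)CCC[C@H](C)CCCC(C)C
F0 | step 8 | none | none
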